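**Retrosynthetic overview**

1. Rivularin A is traced back to 4',5,5'-tribromo-1'H-1,3'-biindole. The three bromines at C2 and C3 of ring A and C2' of ring B go on last by electrophilic bromination.
2. Key disconnection: the N1–C3' bond between the two indoles. It is made by a one-pot C3'–H/N1–H coupling in which 4,5-dibromoindole is converted into its indol-3-yl(mesityl)iodonium salt and this N-arylates 5-bromoindole under copper catalysis.
3. 4,5-Dibromoindole comes from 4,5-dibromoisatin (borane reduction), which comes from 4-bromoisatin (bromination para to nitrogen).
4. No ring is built. Both indole nuclei are bought (5-bromoindole for ring A, 4-bromoisatin for ring B). Ring B is adjusted first, then joined to ring A, then the biindole is tribrominated.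

Assumption: the SMILES has no stereodescriptor and the molecule has no stereocentre, so the target is taken as the constitution shown; the N1–C3' axis is not controlled and the product is racemic about it if the axis is configurationally stable.

**Route**

Step 1
Reactants: 1 4-bromoisatin (4-bromo-1H-indole-2,3-dione)
Product: 2 4,5-dibromoisatin (4,5-dibromo-1H-indole-2,3-dione)
Conditions: Br2 (1.05 equiv), AcOH, 80 °C
Reagents that add atoms: bromine, BrBr
Why: Electrophilic aromatic bromination in which the lactam nitrogen (para), the C3 ketone (meta) and the C4 bromine (ortho) all direct to C5, as in isatin itself, which brominates at C5 before C7; no stereocentre is formed.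

Step 2
Reactants: 2 4,5-dibromoisatin
Product: 5 4,5-dibromo-1H-indole, via 3-hydroxyoxindole 3 (not isolated), via 3-hydroxyindoline 4 (not isolated)
Conditions: BH3·THF (4 equiv), THF, 0 °C → 60 °C; then 1 M HCl, rt
Reagents that add atoms: none
Why: Borane reduces the ketone and then the lactam carbonyl (reductive aromatisation of an isatin), and the resulting racemic 3-hydroxyindoline loses water on acidic work-up to give the aromatic indole, so its stereocentre is irrelevant; aryl bromides are inert to borane.

Step 3
Reactants: 5 4,5-dibromo-1H-indole; 6 5-bromo-1H-indole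
Product: 9 4',5,5'-tribromo-1'H-1,3'-biindole, via iodonium tosylate 7 (not isolated), via iodonium betaine 8 (not isolated)
Conditions: MesI(OH)OTs (1.0 equiv), MeCN, 0 °C → rt, 1 h; then 6 (1.5 equiv), Cu(MeCN)4BF4 (10 mol %), 1,10-phenanthroline (12 mol %), K3PO4 (3 equiv), DMSO, 40 °C
Reagents that add atoms: none
Why: Proposed new method: a one-pot dehydrogenative N1–C3' heterocoupling of two NH-indoles — the trivalent iodine reagent MesI(OH)OTs attacks 5 at its most nucleophilic carbon (C3) to give the unsymmetrical indol-3-yl(mesityl)iodonium salt 7 before the second indole is present, so the roles of the two indoles are fixed by the order of addition; K3PO4 then converts 7 into the neutral betaine 8 (whose nitrogen is no longer a competent nucleophile, which suppresses self-coupling) and lets 6 bind to monovalent copper as an N-bound indolide; copper takes over the less hindered indol-3-yl group from iodine (the 2,6-dimethylated mesityl group is not transferred) and C–N reductive elimination from the resulting trivalent copper aryl amide forms the N1–C3' bond at 40 °C, far below the temperature at which copper inserts into the three C–Br bonds; N- rather than C3-arylation of 6 is enforced by the base and the chelating ligand; the closest known reaction types are the copper-catalysed N-arylation of azoles with diaryliodonium salts and the copper-catalysed C–H amination of electron-rich heteroarenes with amines through heteroaryl(mesityl)iodonium salts made in situ, neither of which has been shown with an NH-indole as the nitrogen partner and an N-unprotected, peri-brominated indol-3-yl iodonium partner; no stereocentre is formed.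

Step 4
Reactants: 9 4',5,5'-tribromo-1'H-1,3'-biindole
Product: 12 rivularin A (2,2',3,4',5,5'-hexabromo-1'H-1,3'-biindole), via tetrabromobiindole 10 (not isolated), via pentabromobiindole 11 (not isolated)
Conditions: NBS (3.1 equiv), DMF, 0 °C → rt, dark
Reagents that add atoms: N-bromosuccinimide, O=C1CCC(=O)N1Br
Why: Electrophilic aromatic bromination at the three most nucleophilic free positions, expected in the order C3 of the N-arylindole ring A, C2' of the 3-substituted NH-indole ring B, then C2 of ring A (the standard 2,3-dibromination of N-substituted indoles), while the benzenoid positions sit on rings already deactivated by bromine; no stereocentre is formed, and the N1–C3' axis becomes tetra-ortho-substituted here without control.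

**Compound list**

1 | 4-bromoisatin (4-bromo-1H-indole-2,3-dione) | O=C1Nc2cccc(Br)c2C1=O | starting material
2 | 4,5-dibromoisatin (4,5-dibromo-1H-indole-2,3-dione) | O=C1Nc2ccc(Br)c(Br)c2C1=O | intermediate
3 | 4,5-dibromo-3-hydroxyindolin-2-one (racemic; present as its borate; not isolated) | O=C1Nc2ccc(Br)c(Br)c2C1O | intermediate
4 | 4,5-dibromoindolin-3-ol (racemic; present as its borane complex; not isolated) | OC1CNc2ccc(Br)c(Br)c12 | intermediate
5 | 4,5-dibromo-1H-indole | Brc1ccc2[nH]ccc2c1Br | intermediate
6 | 5-bromo-1H-indole | Brc1ccc2[nH]ccc2c1 | starting material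
7 | (4,5-dibromo-1H-indol-3-yl)(2,4,6-trimethylphenyl)iodonium 4-methylbenzenesulfonate (not isolated) | Cc1cc(C)c([I+]c2c[nH]c3ccc(Br)c(Br)c23)c(C)c1.Cc1ccc(S(=O)(=O)[O-])cc1 | intermediate
8 | 4,5-dibromo-3-[(2,4,6-trimethylphenyl)iodonio]indol-1-ide (betaine; not isolated) | Cc1cc(C)c([I+]c2c[n-]c3ccc(Br)c(Br)c23)c(C)c1 | intermediate
9 | 4',5,5'-tribromo-1'H-1,3'-biindole [5-bromo-1-(4,5-dibromo-1H-indol-3-yl)-1H-indole] | Brc1ccc2c(c1)ccn2-c1c[nH]c2ccc(Br)c(Br)c12 | intermediate
10 | 3,4',5,5'-tetrabromo-1'H-1,3'-biindole (not isolated) | Brc1ccc2c(c1)c(Br)cn2-c1c[nH]c2ccc(Br)c(Br)c12 | intermediate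
11 | 2',3,4',5,5'-pentabromo-1'H-1,3'-biindole (not isolated) | Brc1ccc2c(c1)c(Br)cn2-c1c(Br)[nH]c2ccc(Br)c(Br)c12 | intermediate
12 | rivularin A, 2,2',3,4',5,5'-hexabromo-1'H-1,3'-biindole (no stereocentre; axis not specified) | Brc1ccc2c(c1)c(Br)c(Br)n2-c1c(Br)[nH]c2ccc(Br)c(Br)c12 | target

**Step count**

Total steps: 4. Longest linear sequence: 4 steps (1 → 2 → 5 → 9 → 12); compound 6 enters at step 3.

**Three steps most likely to fail**

Step 3 (the proposed new coupling). The risks are C3-arylation of 6 instead of N-arylation, decomposition of the N-unprotected iodonium species, and transfer of the mesityl group. The fallback uses known chemistry and sets out from 5. Iodination with I2 and KOH in DMF at rt gives 4,5-dibromo-3-iodo-1H-indole F1. Treatment with NaH and TsCl in THF at 0 °C gives 4,5-dibromo-3-iodo-1-tosyl-1H-indole F2. An Ullmann–Goldberg N-arylation of 6 with F2 (CuI 10 mol %, trans-N,N'-dimethylcyclohexane-1,2-diamine 20 mol %, K3PO4, toluene, 90 °C) follows, in which the C–I bond reacts well ahead of the C–Br bonds, and gives 5-bromo-1-(4,5-dibromo-1-tosyl-1H-indol-3-yl)-1H-indole F3. Removal of the tosyl group with KOH in MeOH/THF at 60 °C brings the sequence back to the route at 9.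

Step 4 (threefold bromination). The risks are incomplete bromination at C2 of ring A, over-bromination of a benzenoid position, and oxidation of the NH-indole ring B. The fallback moves the ring A bromines ahead of the C–N bond formation and sets out from 6. NBS (2.05 equiv) in THF at −78 °C → rt gives 2,3,5-tribromo-1H-indole F4. F4 is used in place of 6 under the conditions of step 3 with the iodonium salt 7 made from 5; its C3 is blocked and its N–H is more acidic, so only N-arylation is possible. This gives 2,3,5-tribromo-1-(4,5-dibromo-1H-indol-3-yl)-1H-indole F5. A single bromination at C2' with pyridinium tribromide (1.0 equiv) in THF/CHCl3 at 0 °C then comes back to the route at 12.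

Step 2 (isatin to indole). The risks are incomplete reduction, a boron-bound amino alcohol that does not eliminate, and over-reduction to the indoline. The fallback removes the two oxygens one at a time and sets out from 2. Wolff–Kishner deoxygenation of the ketone with N2H4·H2O at 130 °C gives 4,5-dibromoindolin-2-one F6. Partial reduction of the lactam with i-Bu2AlH in THF/toluene at 0 °C → rt, followed by dehydration of the hemiaminal on work-up, comes back to the route at 5.

**Further compounds**

F1 | step 3 | 4,5-dibromo-3-iodo-1H-indole | Brc1ccc2[nH]cc(I)c2c1Br
F2 | step 3 | 4,5-dibromo-3-iodo-1-tosyl-1H-indole | Cc1ccc(S(=O)(=O)n2cc(I)c3c(Br)c(Br)ccc32)cc1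
F3 | step 3 | 5-bromo-1-(4,5-dibromo-1-tosyl-1H-indol-3-yl)-1H-indole | Cc1ccc(S(=O)(=O)n2cc(-n3ccc4cc(Br)ccc43)c3c(Br)c(Br)ccc32)cc1
F4 | step 4 | 2,3,5-tribromo-1H-indole | Brc1ccc2[nH]c(Br)c(Br)c2c1
F5 | step 4 | 2,3,5-tribromo-1-(4,5-dibromo-1H-indol-3-yl)-1H-indole | Brc1ccc2c(c1)c(Br)c(Br)n2-c1c[nH]c2ccc(Br)c(Br)c12
F6 | step 2 | 4,5-dibromoindolin-2-one | O=C1Cc2c(Br)c(Br)ccc2N1
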